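Numbering used throughout: each chroman unit is O1, C2, C3, C4, C4a, C5–C8, C8a, and the second unit carries the same locants with a double prime (C2'', C3'', C4''). Rings A are the benzo rings, rings C the pyran rings, rings B the 2‑aryl groups. Compounds 1–11 are those of the steps below.

## The problem

Compound 11 is a 3,3''-biflavanone: two 7,4'-dihydroxyflavanone units joined only by the σ-bond between their α-carbonyl carbons, so that the centre of the molecule is the 1,4-diketone C4(=O)–C3–C3''–C4''(=O) flanked by the benzylic ether carbons C2 and C2''. The four contiguous stereocentres are (2S,3R,2''R,3''S): each ring C is 2,3-trans and the halves are mirror images, so 11 is meso and no absolute control is needed. Within one ring, trans is the thermodynamic arrangement, so C2 and C3 can steer each other, but the unlike C3/C3'' relation has no such bias over the like (C2-symmetric) one and must be set kinetically. Once the ketones exist, both C3–H bonds are enolisable (scrambling, E1cB opening of ring C), C2–O1 is a benzylic ether open to ionisation and hydrogenolysis, and the four phenols do not tolerate oxidants. The enabling feature is that C4(=O)–C3–C3''–C4''(=O) is what ozone leaves of a cyclobutene with a C4=C4'' double bond and a C3–C3'' single bond. That cyclobutene is the valence isomer of the diene C3=C4–C4''=C3'' of a 4,4'-linked bi(2H-chromene), in which both rings C, both O1–C2 bonds and both C2 stereocentres already exist. Because both diene double bonds are endocyclic, a disrotatory 4π closure can only place H3 and H3'' cis, which becomes the meso relation once C4=C4'' is cleaved.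

## Retrosynthesis

**11 ⇒ 10 (four O–benzyl bonds).** The phenols are masked to the end because the route contains a photochemical step and an ozonolysis. Benzyl is preferred to methyl: methyl ethers would need BBr3 on a 1,4-diketone with two enolisable stereocentres and two ionisable C2–O1 bonds, whereas benzyl ethers leave by neutral hydrogenolysis. The forward step must cleave four ArO–CH2Ph bonds faster than the cyclic benzylic C2–O1 bonds.

**10 ⇒ 8 (both C=O bonds joined to a C4=C4'' double bond, via ozonide 9).** Direct C3–C3'' constructions on ketones (enolate dimerisation, twofold chalcone cyclisation) leave the like/unlike question to chance and expose C3 to base. In cyclobutene 8 the relation is encoded as a cis ring fusion, and C3/C3'' carry no adjacent carbonyl, so they are configurationally locked until the penultimate step. Ozone must select the strained, tetrasubstituted, stilbene-like alkene over benzyl ethers and alkoxyarenes, which its much higher rate of reaction makes reasonable.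

**8 ⇒ 7 (C3–C3'' σ-bond cut, π-bond returned to C3=C4 and C3''=C4'').** This retro-4π step removes one ring and two stereocentres and exposes a symmetric dimer. The forward closure must be disrotatory and must take the correct face. Only the meso diene 7 can give the all-trans product, since its two aryl groups lie on the same face and bonding on the other face puts both trans to the new bond. The C2-symmetric diastereomer has one aryl group on each face and must give one cis ring.

**7 ⇒ 5 (C4–C4' bond; boronate 6 in situ).** The symmetric diene comes from one monomer by reductive homocoupling of enol triflate 5. The alternative of pinacol coupling of 4 and twofold dehydration passes through a diol with four stereocentres and needs acid on a flavene whose C2–O1 bond is allylic, benzylic and activated by a 4-alkoxyaryl group. The palladium route stays neutral to basic. Its price is that racemic 5 gives heterochiral (meso) and homochiral coupling products statistically, so 7 must be separated.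

**5 ⇒ 4 ⇒ 3 ⇒ 1 + 2.** Enol triflate 5 is the O-sulfonylated enol of flavanone 4. Flavanone 4 is the oxa-Michael isomer of chalcone 3, which is the Claisen–Schmidt product of commercial acetophenone 1 and aldehyde 2. Racemic 4 is wanted, because the meso target needs both C2 configurations.

## Roads not taken

Alternative 1: The cut is at the two aryl–carbonyl bonds C4–C4a and C4''–C4a'', and later at O1–C2 and O1''–C2''. The forward key step is a twofold AlCl3 Friedel–Crafts acylation in which the arene 1,3-dimethoxybenzene A3 is acylated by the meso-2,3-bis(4-methoxybenzyl)succinyl dichloride A2, giving the meso diketone A1. Selective ortho-demethylation and an oxidative benzylic C–H cyclisation would then close both rings C.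
- Merits: the unlike C3/C3'' relation is set early on a lignan-type succinate, the arene A3 is a cheap commodity, and every step up to A1 is classical, scalable and free of photochemistry. In this respect it is better than the chosen plan.
- Weak points: the α-stereocentres of A2 and A1 sit next to acyl groups under AlCl3/HCl and can epimerise; the γ-keto acid chloride formed after the first acylation of A3 tends to close to an enol lactone; AlCl3 also demethylates. Most seriously, oxidation of the benzylic CH2 β to a ketone invites dehydrogenation to the enone, which destroys the C3 stereocentre the route was built around.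
- Comparison: the chosen plan creates C3/C3'' in a step that can only give the cis relation, never exposes them to Lewis acid, and has both O1–C2 bonds from step 2. It is also shorter (7 steps against an estimated 8–10).

Alternative 2: The cut is the same C4=C4'' cleavage, but the cyclobutene would be assembled by intermolecular [2+2] photocycloaddition of the diarylalkyne A6, bis[4-methoxy-2-(methoxymethoxy)phenyl]acetylene, to the cis-dioxepine A7. The forward key step is ozonolysis of the resulting bicyclic cyclobutene A5 to the dioxepane diketone A4. Acetonide and MOM removal, two benzylic C–O ring closures and O-demethylation would follow.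
- Merits: the key step is ordinary ozonolysis, and no photolabile 2H-chromene is carried. Here it is better than the chosen plan, whose key step is unproven and whose diene can epimerise at C2 under light.
- Weak points: the uncertainty moves to the bimolecular photocycloaddition of an electron-rich diarylalkyne to a hindered, unactivated 1,2-disubstituted alkene, whose stilbene-like product absorbs the same light. A6 and A7 each need several steps, and the end game must close two rings at ionisable benzylic centres and then remove methyl ethers with a strong Lewis acid.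
- Comparison: the chosen plan uses the same reliable ozonolysis but reaches its cyclobutene by a unimolecular closure of a preformed diene, with both rings C already closed, in about half the steps.

Alternative 3: The cut is at O1–C2 and O1''–C2'', combined with a sacrificial C2–C2'' bond. Two chalcone units held head-to-head by a temporary tether would photodimerise and, after tether removal, give cyclobutane A9. The forward key step is a two-electron oxidation that breaks C2–C2'' while the ortho-phenols trap the benzylic cations, giving the meso tetramethyl ether A8.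
- Merits: chalcone [2+2] dimerisation is well known, the cis-diaroyl cyclobutane encodes the unlike C3/C3'' relation as in the chosen plan, and C2 is free to settle trans during ring closure. No diastereomer separation and no ozonolysis are needed, which is a real advantage.
- Weak points: head-to-head syn selectivity in solution needs the tether (extra steps); cyclobutane radical cations usually revert fully to two alkenes, which would also break the C3–C3'' bond; the oxidant can dehydrogenate flavanones; A8 still needs BBr3.
- Comparison: step count is similar and both key steps are speculative. The chosen plan forms exactly the bond that is kept, leaves no doubt about which bond the cleavage step breaks, and ends with a neutral deprotection.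

Key step: step 5

Remark on the chemistry: racemic flavanone is used on purpose; 4, 5 and 6 are racemates drawn as the 2S enantiomer, whereas 7, 8, 9, 10 and 11 are achiral meso compounds, so only diastereocontrol is required.

## Route

Step 1
Reactants: 1 1-[4-(benzyloxy)-2-hydroxyphenyl]ethan-1-one; 2 4-(benzyloxy)benzaldehyde
Product: 3 (E)-1-[4-(benzyloxy)-2-hydroxyphenyl]-3-[4-(benzyloxy)phenyl]prop-2-en-1-one
Conditions: KOH (50% aq.), EtOH, rt
Reagents that add atoms: none
Why: Claisen–Schmidt condensation: the methyl ketone enolate adds to the non-enolisable aldehyde and the aldol dehydrates to the (E)-enone under thermodynamic control; the 2'-OH is carried as its phenoxide and benzyl ethers are inert to base.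

Step 2
Reactants: 3 (E)-1-[4-(benzyloxy)-2-hydroxyphenyl]-3-[4-(benzyloxy)phenyl]prop-2-en-1-one
Product: 4 racemic 7-(benzyloxy)-2-[4-(benzyloxy)phenyl]chroman-4-one
Conditions: NaOAc, EtOH/H2O, reflux
Reagents that add atoms: none
Why: Intramolecular oxa-Michael addition of the 2'-phenoxide to the enone, the standard chalcone–flavanone isomerisation; C2 is formed as a racemate, which the meso target requires, and unreacted 3 can be recycled because the reaction is an equilibrium.

Step 3
Reactants: 4 racemic 7-(benzyloxy)-2-[4-(benzyloxy)phenyl]chroman-4-one
Product: 5 racemic 7-(benzyloxy)-2-[4-(benzyloxy)phenyl]-2H-chromen-4-yl trifluoromethanesulfonate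
Conditions: Tf2O, 2,6-di-tert-butyl-4-methylpyridine, CH2Cl2, 0 °C → rt
Reagents that add atoms: trifluoromethanesulfonic anhydride, O=S(=O)(OS(=O)(=O)C(F)(F)F)C(F)(F)F
Why: Enol triflate formation by O-sulfonylation of the ketone and loss of H3 to the hindered pyridine (soft enolisation); only C3 bears α-hydrogens, and avoiding a free enolate suppresses E1cB opening of ring C; C2 is untouched.

Step 4
Reactants: 5 racemic 7-(benzyloxy)-2-[4-(benzyloxy)phenyl]-2H-chromen-4-yl trifluoromethanesulfonate (two molecules)
Product: 7 (2R,2'S)-7,7'-bis(benzyloxy)-2,2'-bis[4-(benzyloxy)phenyl]-2H,2'H-4,4'-bichromene (meso), via racemic chromen-4-yl pinacol boronate 6 (not isolated)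
Conditions: B2pin2 (0.5 equiv), PdCl2(dppf) (5 mol %), K3PO4, 1,4-dioxane/H2O, 80 °C
Reagents that add atoms: none
Why: One-pot Miyaura borylation and Suzuki–Miyaura coupling: half of the alkenyl triflate becomes boronate 6, which couples with the remaining 5 to form C4–C4' under basic conditions that the acid-labile flavene tolerates. Heterochiral coupling gives meso 7 and homochiral coupling its C2-symmetric diastereomer in the expected statistical proportion; 7 is to be isolated by crystallisation or chromatography on base-deactivated silica.

Step 5
Reactants: 7 (2R,2'S)-7,7'-bis(benzyloxy)-2,2'-bis[4-(benzyloxy)phenyl]-2H,2'H-4,4'-bichromene (meso)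
Product: 8 meso cis-fused cyclobutene (2R,3R,2''S,3''S): 7,7''-bis(benzyloxy)-2,2''-bis[4-(benzyloxy)phenyl]-3,3''-bichroman with an added C4=C4'' double bond, four-membered ring C3–C4=C4''–C3'', H3 cis to H3'', each 2-aryl group trans to the C3–C3'' bond
Conditions: hν (300–313 nm, Pyrex filter), degassed toluene (about 3 mM), Ar, 0–10 °C, to partial conversion
Reagents that add atoms: none
Why: Proposed new method: direct singlet excitation of the cisoid conformer of the diene C3=C4–C4''=C3'' should trigger the orbital-symmetry-allowed disrotatory 4π electrocyclisation that forms the C3–C3'' σ-bond and moves the π-bond to C4=C4''; the closest known reaction type is the photochemical closure of 1,1'-bicycloalkenyls and 2,3-diaryl-1,3-butadienes to cyclobutenes, which has not been shown on a 4,4'-bi(2H-chromene). The one ring closed is the cyclobutene (C3, C4, C4'', C3''), by 4π disrotatory closure; since each double bond lies in a six-membered ring, H3 and H3'' are the inward substituents and must end cis. The new stereocentres C3 and C3'' are thus fixed relative to each other by the disrotatory mode and the ring constraint, and relative to C2/C2'' by the sense of disrotation. In meso 7 both 2-aryl groups lie on the same face of the cisoid diene, so the bond should form through the lobes on the opposite face, which leaves both aryl groups exo on the folded core and trans to the C3–C3'' bond. The opposite sense would push both aryl groups into the concave face against each other. The selectivity needed is this facial choice together with chemoselectivity over the reversible photochromic 6π opening of the 2H-chromene rings, which recloses thermally and has no irreversible hydrogen-shift exit because C2 bears no alkyl group. Secondary photochemistry of the stilbene-like product is limited by the long-wavelength cut-off, dilution, exclusion of oxygen and partial conversion, and the cross-conjugated diene has no six-electron photocyclisation path.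

Step 6
Reactants: 8 meso cis-fused cyclobutene (2R,3R,2''S,3''S)
Product: 10 (2S,3R,2''R,3''S)-7,7''-bis(benzyloxy)-2,2''-bis[4-(benzyloxy)phenyl]-[3,3''-bichromane]-4,4''-dione (meso), via bridged secondary ozonide 9 (not isolated)
Conditions: O3 (titrated, Sudan Red 7B end point), CH2Cl2, −78 °C; then PPh3, −78 °C → rt
Reagents that add atoms: ozone, [O-][O+]=O
Why: Ozonolysis: cycloaddition of ozone to the strained, electron-rich tetrasubstituted C4=C4'' bond from the open H3/H3'' face, cycloreversion and recombination give ozonide 9, which PPh3 reduces to the two aryl ketones. The C3–C3'' bond and all four stereocentres are spectators, and the C3 descriptors change only because C4 gains CIP priority; titrating the ozone spares benzyl ethers and alkoxyarenes.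

Step 7
Reactants: 10 (2S,3R,2''R,3''S)-7,7''-bis(benzyloxy)-2,2''-bis[4-(benzyloxy)phenyl]-[3,3''-bichromane]-4,4''-dione (meso)
Product: 11 (2S,3R,2''R,3''S)-7,7''-dihydroxy-2,2''-bis(4-hydroxyphenyl)-[3,3''-bichromane]-4,4''-dione (meso; CNP0231820.1)
Conditions: H2 (1 atm), 10% Pd/C, EtOAc/THF, rt
Reagents that add atoms: none
Why: Hydrogenolysis of the four benzyl aryl ethers over palladium on carbon under neutral conditions frees the phenols without enolising C3 or ionising C2, so the configuration from steps 4 and 5 is kept.

## Compound list

1 | 1-[4-(benzyloxy)-2-hydroxyphenyl]ethan-1-one | CC(=O)c1ccc(OCc2ccccc2)cc1O | starting material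
2 | 4-(benzyloxy)benzaldehyde | O=Cc1ccc(OCc2ccccc2)cc1 | starting material
3 | (E)-1-[4-(benzyloxy)-2-hydroxyphenyl]-3-[4-(benzyloxy)phenyl]prop-2-en-1-one | O=C(/C=C/c1ccc(OCc2ccccc2)cc1)c1ccc(OCc2ccccc2)cc1O | intermediate
4 | racemic 7-(benzyloxy)-2-[4-(benzyloxy)phenyl]chroman-4-one (2S drawn) | O=C1C[C@@H](c2ccc(OCc3ccccc3)cc2)Oc2cc(OCc3ccccc3)ccc21 | intermediate
5 | racemic 7-(benzyloxy)-2-[4-(benzyloxy)phenyl]-2H-chromen-4-yl trifluoromethanesulfonate (2S drawn) | O=S(=O)(OC1=C[C@@H](c2ccc(OCc3ccccc3)cc2)Oc2cc(OCc3ccccc3)ccc21)C(F)(F)F | intermediate
6 | racemic 2-{7-(benzyloxy)-2-[4-(benzyloxy)phenyl]-2H-chromen-4-yl}-4,4,5,5-tetramethyl-1,3,2-dioxaborolane (2S drawn) | CC1(C)OB(OC1(C)C)C1=C[C@@H](c2ccc(OCc3ccccc3)cc2)Oc2cc(OCc3ccccc3)ccc21 | intermediate (not isolated)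
7 | (2R,2'S)-7,7'-bis(benzyloxy)-2,2'-bis[4-(benzyloxy)phenyl]-2H,2'H-4,4'-bichromene (meso) | C1(C2=C[C@H](c3ccc(OCc4ccccc4)cc3)Oc3cc(OCc4ccccc4)ccc32)=C[C@@H](c2ccc(OCc3ccccc3)cc2)Oc2cc(OCc3ccccc3)ccc21 | intermediate
8 | meso cis-fused cyclobutene (2R,3R,2''S,3''S): ring C3–C4=C4''–C3'', H3/H3'' cis, 2-aryl groups trans to the C3–C3'' bond, 7,7''-bis(benzyloxy), 2,2''-bis[4-(benzyloxy)phenyl] | C12=C3c4ccc(OCc5ccccc5)cc4O[C@H](c4ccc(OCc5ccccc5)cc4)[C@H]3[C@H]1[C@H](c1ccc(OCc3ccccc3)cc1)Oc1cc(OCc3ccccc3)ccc12 | intermediate
9 | bridged secondary ozonide of 8 (C4 and C4'' joined by one ether oxygen and one peroxide bridge, the peroxide on the H3/H3'' face; bridgehead configuration is erased on reduction) | O1[C@]23OO[C@]14c5ccc(OCc6ccccc6)cc5O[C@@H](c5ccc(OCc6ccccc6)cc5)[C@@H]4[C@@H]2[C@@H](c2ccc(OCc4ccccc4)cc2)Oc2cc(OCc4ccccc4)ccc32 | intermediate (not isolated)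
10 | (2S,3R,2''R,3''S)-7,7''-bis(benzyloxy)-2,2''-bis[4-(benzyloxy)phenyl]-[3,3''-bichromane]-4,4''-dione (meso) | O=C1c2ccc(OCc3ccccc3)cc2O[C@H](c2ccc(OCc3ccccc3)cc2)[C@H]1[C@@H]1C(=O)c2ccc(OCc3ccccc3)cc2O[C@H]1c1ccc(OCc2ccccc2)cc1 | intermediate
11 | (2S,3R,2''R,3''S)-7,7''-dihydroxy-2,2''-bis(4-hydroxyphenyl)-[3,3''-bichromane]-4,4''-dione (meso) | O=C1c2ccc(O)cc2O[C@H](c2ccc(O)cc2)[C@H]1[C@@H]1C(=O)c2ccc(O)cc2O[C@H]1c1ccc(O)cc1 | target

## Step count and least certain steps

Total: 7 steps. Longest linear sequence: 7 steps (from 1 or 2).

**Step 5 (key step, proposed new method).** Three processes may defeat it: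
- inefficient closure, because most excited molecules sit in transoid or strongly twisted conformers and decay unproductively;
- epimerisation at C2 through the photochromic ring opening before closure, which would erode the meso configuration and give a cis ring;
- secondary photoreaction of the stilbene-like product (dimerisation, photo-oxidation).

Fallback by known chemistry, setting out from 1 and returning at 10: oxidative enolate homocoupling of the dianion of 1 (LiN(iPr)2, then CuCl2) gives 1,4-bis[4-(benzyloxy)-2-hydroxyphenyl]butane-1,4-dione F1. Twofold Claisen–Schmidt condensation with 2 gives the bis(benzylidene) diketone F2. Twofold oxa-Michael closure (NaOAc, EtOH, reflux) gives 10 with trans rings under thermodynamic control. The like/unlike relation is not controlled in this fallback, so meso 10 must be separated from its C2-symmetric diastereomer before step 7.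

**Step 4.** The heterochiral and homochiral coupling products form together and may fail to separate, since they differ only in two remote stereocentres; protodeboronation of 6 can also lower conversion. Fallback, setting out from 5 and returning at 11: the coupling mixture is taken on unseparated. The C2-symmetric diene F3 then passes through steps 5–7 beside 7, giving the cis,trans cyclobutene F4, the cis,trans diketone F5 and the 2''-epimer of the target F6. Warming F6 in weakly acidic aqueous ethanol should epimerise the cis C2'' by reversible ring opening to a 4'-quinone methide, the path by which 3-substituted 4'-hydroxyflavanones such as dihydroflavonols epimerise at C2, and should converge on all-trans 11. The risk there is concurrent enolisation at C3.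

**Step 3.** Ring C may open by β-elimination of the phenoxide during enolisation, or the electron-rich ketone may sulfonylate incompletely. Fallback, setting out from 4 and returning at 7: pinacol coupling of 4 with SmI2 (THF/HMPA) gives the 4,4'-diol F7 as a mixture of C4 epimers, and twofold dehydration (POCl3, pyridine) gives 7 together with its C2-symmetric diastereomer, to be separated as in step 4.

**Step 6.** Over-oxidation of benzyl ether C–H bonds or alkoxyarenes, slow reduction of the tetrasubstituted ozonide, or epimerisation at C3 by acidic peroxidic by-products may occur. Fallback, setting out from 8 and returning at 10: stoichiometric OsO4 in pyridine (NaHSO3 work-up) dihydroxylates C4=C4'' from the H3/H3'' face to the cis-diol F8, and Pb(OAc)4 cleaves the glycol to 10.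

**Step 7.** Over-reduction may occur, namely hydrogenolysis of the cyclic benzylic C2–O1 bonds or reduction of the aryl ketones. Fallback, from 10 directly to 11: Lewis-acid debenzylation with BCl3 and pentamethylbenzene as cation scavenger in CH2Cl2 at −78 °C, which involves no hydrogen and makes no new intermediate.

## Further compounds

F1 | step 5 | 1,4-bis[4-(benzyloxy)-2-hydroxyphenyl]butane-1,4-dione | O=C(CCC(=O)c1ccc(OCc2ccccc2)cc1O)c1ccc(OCc2ccccc2)cc1O
F2 | step 5 | (2E,3E)-2,3-bis[4-(benzyloxy)benzylidene]-1,4-bis[4-(benzyloxy)-2-hydroxyphenyl]butane-1,4-dione | O=C(c1ccc(OCc2ccccc2)cc1O)/C(=C/c1ccc(OCc2ccccc2)cc1)C(=C/c1ccc(OCc2ccccc2)cc1)\C(=O)c1ccc(OCc2ccccc2)cc1O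
F3 | step 4 | racemic (2R,2'R)-7,7'-bis(benzyloxy)-2,2'-bis[4-(benzyloxy)phenyl]-2H,2'H-4,4'-bichromene (2R,2'R drawn) | C1(C2=C[C@H](c3ccc(OCc4ccccc4)cc3)Oc3cc(OCc4ccccc4)ccc32)=C[C@H](c2ccc(OCc3ccccc3)cc2)Oc2cc(OCc3ccccc3)ccc21
F4 | step 4 | racemic cis,trans cyclobutene (2R,3R,2''R,3''S drawn): as 8 but with the 2''-aryl group cis to the C3–C3'' bond | C12=C3c4ccc(OCc5ccccc5)cc4O[C@@H](c4ccc(OCc5ccccc5)cc4)[C@H]3[C@H]1[C@H](c1ccc(OCc3ccccc3)cc1)Oc1cc(OCc3ccccc3)ccc12
F5 | step 4 | racemic (2R,3S,2''R,3''R)-7,7''-bis(benzyloxy)-2,2''-bis[4-(benzyloxy)phenyl]-[3,3''-bichromane]-4,4''-dione (one ring trans, one cis) | O=C1c2ccc(OCc3ccccc3)cc2O[C@@H](c2ccc(OCc3ccccc3)cc2)[C@@H]1[C@H]1C(=O)c2ccc(OCc3ccccc3)cc2O[C@H]1c1ccc(OCc2ccccc2)cc1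
F6 | step 4 | racemic (2R,3S,2''R,3''R)-7,7''-dihydroxy-2,2''-bis(4-hydroxyphenyl)-[3,3''-bichromane]-4,4''-dione (2''-epimer of 11) | O=C1c2ccc(O)cc2O[C@@H](c2ccc(O)cc2)[C@@H]1[C@H]1C(=O)c2ccc(O)cc2O[C@H]1c1ccc(O)cc1
F7 | step 3 | (2R,2'S)-7,7'-bis(benzyloxy)-2,2'-bis[4-(benzyloxy)phenyl]-[4,4'-bichromane]-4,4'-diol (mixture of C4/C4' epimers) | OC1(C[C@H](c2ccc(OCc3ccccc3)cc2)Oc2cc(OCc3ccccc3)ccc21)C1(O)C[C@@H](c2ccc(OCc3ccccc3)cc2)Oc2cc(OCc3ccccc3)ccc21
F8 | step 6 | meso cis-4,4''-diol of 8 (cyclobutane-1,2-diol, both OH on the H3/H3'' face) | O[C@]12[C@@]3(O)c4ccc(OCc5ccccc5)cc4O[C@H](c4ccc(OCc5ccccc5)cc4)[C@H]3[C@H]1[C@H](c1ccc(OCc3ccccc3)cc1)Oc1cc(OCc3ccccc3)ccc12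
F0 | step 7 | none | none
A1 | alternative 1 | meso-1,4-bis(2,4-dimethoxyphenyl)-2,3-bis(4-methoxybenzyl)butane-1,4-dione | O=C(c1ccc(OC)cc1OC)[C@@H](Cc1ccc(OC)cc1)[C@@H](Cc1ccc(OC)cc1)C(=O)c1ccc(OC)cc1OC
A2 | alternative 1 | meso-2,3-bis(4-methoxybenzyl)succinyl dichloride | O=C(Cl)[C@@H](Cc1ccc(OC)cc1)[C@@H](Cc1ccc(OC)cc1)C(Cl)=O
A3 | alternative 1 | 1,3-dimethoxybenzene | COc1cccc(OC)c1
A4 | alternative 2 | meso cis-5,6-bis[4-methoxy-2-(methoxymethoxy)benzoyl]-4,7-bis(4-methoxyphenyl)-2,2-dimethyl-1,3-dioxepane | O1C(C)(C)O[C@H](c2ccc(OC)cc2)[C@@H](C(=O)c2ccc(OC)cc2OCOC)[C@@H](C(=O)c2ccc(OC)cc2OCOC)[C@@H]1c1ccc(OC)cc1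
A5 | alternative 2 | meso cis-fused 8,9-bis[4-methoxy-2-(methoxymethoxy)phenyl]-2,6-bis(4-methoxyphenyl)-4,4-dimethyl-3,5-dioxabicyclo[5.2.0]non-8-ene | O1C(C)(C)O[C@H](c2ccc(OC)cc2)[C@H]2C(c3ccc(OC)cc3OCOC)=C(c3ccc(OC)cc3OCOC)[C@H]2[C@@H]1c1ccc(OC)cc1
A6 | alternative 2 | bis[4-methoxy-2-(methoxymethoxy)phenyl]acetylene | COCOc1cc(OC)ccc1C#Cc1ccc(OC)cc1OCOC
A7 | alternative 2 | meso cis-4,7-bis(4-methoxyphenyl)-2,2-dimethyl-4,7-dihydro-1,3-dioxepine | CC1(C)O[C@H](c2ccc(OC)cc2)C=C[C@H](c2ccc(OC)cc2)O1
A8 | alternative 3 | (2S,3R,2''R,3''S)-7,7''-dimethoxy-2,2''-bis(4-methoxyphenyl)-[3,3''-bichromane]-4,4''-dione (meso) | O=C1c2ccc(OC)cc2O[C@H](c2ccc(OC)cc2)[C@H]1[C@@H]1C(=O)c2ccc(OC)cc2O[C@H]1c1ccc(OC)cc1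
A9 | alternative 3 | meso r-1,c-2-bis(2-hydroxy-4-methoxybenzoyl)-t-3,t-4-bis(4-methoxyphenyl)cyclobutane | [C@H]1(C(=O)c2ccc(OC)cc2O)[C@@H](C(=O)c2ccc(OC)cc2O)[C@H](c2ccc(OC)cc2)[C@@H]1c1ccc(OC)cc1
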